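To whoever takes the bench from me: this flask holds X, charged at 0.20 M, turning into G, and you will read it at 15 min.

| flask | X | remark | time |
|---|---|---|---|
| teal | 0.13 M | run made earlier |  |
| blue | 0.30 M | run made earlier |  |
| flask | 0.20 M |  | 15 min |

- teal (time / min: G / %, X / %): 2.50: 85.1, 13.9; 5.00: 94.8, 4.9; 8.00: 93.0, 7.0; 10.0: 95.9, 6.9; 12.0: 94.1, 5.7; 15.0: 95.8, 4.9
- blue (time / min: G / %, X / %): 2.50: 88.3, 13.4; 5.00: 96.4, 5.6; 8.00: 97.0, 2.6; 10.0: 96.8, 3.2; 12.0: 96.2, 1.9; 15.0: 98.6, 2.0

(scatter of a reading: 1 percentage point)

- the earlier runs were read with a standard deviation of 1 percentage point
- a reading or a percentage of G counts all its forms, free or not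
- the reaction counts as stopped when no species that holds the X changes by six tenths of a point or more over the second half of the time

- which holds at 15 min: what has brought the reaction to rest, or that it has not come to rest (forward and back rates have come level / it is still moving / all of X has reacted)
- amount of G at 15 min, in percent of the X charged

From 8.00 min on, X averages 7.96 mM in the teal run and 7.28 mM in the blue run, although their charges differ. Their mean, 7.62 mM, I call the floor c_f: the concentration of X left once the readings stop falling.

I treat X as a first-order lag settling onto that floor, its excess shrinking as exp(−t/τ), with τ the time constant. The first blue reading gives τ = 1.14 min, so about 13.2 time constants pass before you read. I therefore reckon this flask at rest, with X at c_f over the charge, 3.81 %, and G at 96.2 %. Leave the charge alone, since c_f is a concentration and the share of X left depends on the charge.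

The forecast says forward and back rates have come level and 96.3 %, on the ground that “residual X is roughly constant”. The flask gives forward and back rates have come level and 96.4 %.

    X ⇌ G (K = 2.90, k = 0.0150 s⁻¹)
    E ⇌ G, rate k2*(cs2 - [G]) while solid is left; crystals form when [G] > cs2 (solubility = 21.0 mM, k = 0.610 s⁻¹)

Dissolved G has a ceiling of 21 mM, and the excess leaves solution as crystals E, which hold 85.9 % of this flask's charge at 15.0 min, counted in G. Of the reasons I can show, this ceiling has the largest single effect: the same run without it ends at 74.4 % G, against 96.4 %. This flask holds 3.6 % X, against my 3.81 %. For the neighbour flask charged at 0.050 M, c_f gives 15.2 % X, and that flask holds 14 %.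

The data are calculated from invented constants; scatter was added.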